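**Retrosynthetic overview**
1. Plakortone N ⇐ its O-benzyl ether; only a hydrogenolysis remains after the core is built.
2. Both rings are opened in one disconnection, the C3–C4 bond and the lactone C–O bond, giving an acyclic enal–ketone R(Me)C(O–CH=CH–CHO)–CH2–COMe. The enal β-carbon (C3) acts as a carbene-generated homoenolate on the C4 ketone; the tetrahydrofuran closes first and the γ-lactone second, in the same flask.
3. Enal ether ⇐ tertiary β-hydroxy ketone + propynal (O–C3 bond by oxa-Michael addition).
4. β-Hydroxy ketone ⇐ 14-aryltetradecan-2-one by catalytic asymmetric allylboration (sets C6) and Wacker oxidation.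
5. Ketone ⇐ 1-(benzyloxy)-4-bromobenzene + 1,11-dibromoundecane + ethyl acetoacetate.

Assumption: conjugate bases and salts of numbered compounds, and catalyst-bound species inside a catalytic cycle, are treated as mechanism and not numbered as separate compounds.
Numbering used in the text: C1 = lactone carbonyl, C2 = CH2, C3 = ring-fusion CH–O, C4 = ring-fusion C(Me)–O(lactone), C5 = ring CH2, C6 = C(Me)(chain)–O, C7–C18 = chain; the target is 3S,4S,6S.

**Route**

Step 1
Reactants: 1 1-(benzyloxy)-4-bromobenzene; 2 1,11-dibromoundecane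
Product: 4 1-(benzyloxy)-4-(11-bromoundecyl)benzene, via [4-(benzyloxy)phenyl]magnesium bromide 3 (not isolated)
Conditions: Mg, THF, reflux; then added to 2 (3 equiv, excess recovered), Li2CuCl4 (3 mol%), THF, −10 °C to rt
Reagents that add atoms: none
Why: Kochi-type copper-catalysed Grignard cross-coupling of an aryl Grignard reagent with a primary alkyl bromide, the excess of dibromide keeping the coupling at mono-substitution.

Step 2
Reactants: 4 1-(benzyloxy)-4-(11-bromoundecyl)benzene; 5 ethyl acetoacetate
Product: 8 14-[4-(benzyloxy)phenyl]tetradecan-2-one, via alkylated keto ester 6 (not isolated), via keto acid 7 (not isolated)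
Conditions: 5 (1.5 equiv), NaOEt, EtOH, reflux; then 2 M NaOH, EtOH/H2O, rt; then 2 M HCl, 60 °C
Reagents that add atoms: none
Why: acetoacetic ester synthesis (SN2 alkylation of the stabilised enolate, saponification, thermal decarboxylation of the β-keto acid), to which the benzyl aryl ether is inert.

Step 3
Reactants: 8 14-[4-(benzyloxy)phenyl]tetradecan-2-one; 9 diisopropyl allylboronate
Product: 11 (4S)-16-[4-(benzyloxy)phenyl]-4-methylhexadec-1-en-4-ol, via borate ester 10 (not isolated)
Conditions: 9 (1.5 equiv), (R)-3,3'-dibromo-1,1'-bi-2-naphthol (15 mol%), PhCF3/PhMe 3:1, −35 °C; aqueous NaHCO3 work-up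
Reagents that add atoms: none
Why: chiral-diol-catalysed asymmetric allylboration of a ketone, in which exchange of one isopropoxy group for the diol gives an activated allylboronate that reacts through a closed chair transition state with the long chain equatorial and methyl axial, delivering allyl to the Re face (sense taken by analogy with other methyl ketones) and so setting C6 as S.

Step 4
Reactants: 11 (4S)-16-[4-(benzyloxy)phenyl]-4-methylhexadec-1-en-4-ol
Product: 12 (4S)-16-[4-(benzyloxy)phenyl]-4-hydroxy-4-methylhexadecan-2-one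
Conditions: PdCl2 (10 mol%), CuCl (1 equiv), O2 (1 atm), DMF/H2O 7:1, rt
Reagents that add atoms: water, O
Why: Tsuji–Wacker oxidation, where Markovnikov hydroxypalladation and β-hydride elimination turn the terminal alkene into the methyl ketone without touching the tertiary carbinol stereocentre or the benzyl ether.

Step 5
Reactants: 13 propargyl alcohol
Product: 14 propynal
Conditions: activated MnO2 (10 equiv), CH2Cl2, rt; filtered and used at once as a cold titrated CH2Cl2 solution
Reagents that add atoms: none
Why: selective surface oxidation of a propargylic alcohol to the ynal by MnO2, with no over-oxidation and a simple filtration as work-up.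

Step 6
Reactants: 12 (4S)-16-[4-(benzyloxy)phenyl]-4-hydroxy-4-methylhexadecan-2-one; 14 propynal
Product: 15 (2E)-3-({(4S)-16-[4-(benzyloxy)phenyl]-4-methyl-2-oxohexadecan-4-yl}oxy)prop-2-enal
Conditions: 14 (1.5 equiv), PMe3 (10 mol%), CH2Cl2, −20 to 0 °C; volatiles removed, quick filtration through neutral silica
Reagents that add atoms: none
Why: phosphine-catalysed oxa-Michael addition of a hindered tertiary alcohol to an activated alkyne, giving the E β-alkoxy enal under essentially neutral conditions that leave the C6 stereocentre (no bond to it is broken) and the ketone untouched.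

Step 7
Reactants: 15 (2E)-3-({(4S)-16-[4-(benzyloxy)phenyl]-4-methyl-2-oxohexadecan-4-yl}oxy)prop-2-enal
Product: 16 (1S,5S,7S)-7-{12-[4-(benzyloxy)phenyl]dodecyl}-1,7-dimethyl-2,6-dioxabicyclo[3.3.0]octan-3-one (cis-fused; bridgehead methyl, bridgehead H and the C12 chain on the convex face, the other methyl on the concave face)
Conditions: cis-2-mesityl-5a,10b-dihydro-4H,6H-indeno[2,1-b][1,2,4]triazolo[4,3-d][1,4]oxazin-2-ium chloride (10 mol%; enantiomer chosen for the (1S,5S,7S) product), KOtBu (8 mol%), THF, 4 Å molecular sieves, 25 °C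
Reagents that add atoms: none
Why: Proposed new method: the N-mesityl triazolylidene adds to the aldehyde to give a Breslow intermediate whose β-carbon (C3, normally electrophilic, here a homoenolate) attacks the tethered methyl ketone in a 5-exo closure that forms the C3–C4 bond and the tetrahydrofuran, after which the C4 alkoxide acylates the acyl azolium to close the γ-lactone and release the catalyst (closest known reaction type: carbene-catalysed homoenolate annulation of enals with ketones to γ-butyrolactones, including tethered cases that give fused bicyclic lactones); the cis fusion at C3/C4 is enforced because only the cis alkoxide can reach the acyl azolium, and the Re(C3)-to-Re(C4) pairing that gives 3S,4S is set by the chiral catalyst and reinforced by the substrate, which places the C12 chain on the convex face and the C6 methyl on the concave face.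

Step 8
Reactants: 16 (1S,5S,7S)-7-{12-[4-(benzyloxy)phenyl]dodecyl}-1,7-dimethyl-2,6-dioxabicyclo[3.3.0]octan-3-one
Product: 17 plakortone N, (1S,5S,7S)-7-[12-(4-hydroxyphenyl)dodecyl]-1,7-dimethyl-2,6-dioxabicyclo[3.3.0]octan-3-one
Conditions: H2 (1 atm), Pd/C (10 wt%), EtOAc, rt
Reagents that add atoms: none
Why: catalytic hydrogenolysis of the benzyl aryl ether, to which the lactone, the tertiary ether and all three stereocentres are inert.

**Compound list**
1 | 1-(benzyloxy)-4-bromobenzene | Brc1ccc(OCc2ccccc2)cc1 | starting material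
2 | 1,11-dibromoundecane | BrCCCCCCCCCCCBr | starting material
3 | [4-(benzyloxy)phenyl]magnesium bromide | Br[Mg]c1ccc(OCc2ccccc2)cc1 | intermediate
4 | 1-(benzyloxy)-4-(11-bromoundecyl)benzene | BrCCCCCCCCCCCc1ccc(OCc2ccccc2)cc1 | intermediate
5 | ethyl acetoacetate | CCOC(=O)CC(C)=O | starting material
6 | ethyl 2-acetyl-13-[4-(benzyloxy)phenyl]tridecanoate (racemic at C2) | CCOC(=O)C(CCCCCCCCCCCc1ccc(OCc2ccccc2)cc1)C(C)=O | intermediate
7 | 2-acetyl-13-[4-(benzyloxy)phenyl]tridecanoic acid (racemic at C2) | OC(=O)C(CCCCCCCCCCCc1ccc(OCc2ccccc2)cc1)C(C)=O | intermediate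
8 | 14-[4-(benzyloxy)phenyl]tetradecan-2-one | CC(=O)CCCCCCCCCCCCc1ccc(OCc2ccccc2)cc1 | intermediate
9 | diisopropyl allylboronate | C=CCB(OC(C)C)OC(C)C | starting material
10 | diisopropyl (4S)-16-[4-(benzyloxy)phenyl]-4-methylhexadec-1-en-4-yl borate | C[C@](OB(OC(C)C)OC(C)C)(CCCCCCCCCCCCc1ccc(OCc2ccccc2)cc1)CC=C | intermediate
11 | (4S)-16-[4-(benzyloxy)phenyl]-4-methylhexadec-1-en-4-ol | C[C@](O)(CCCCCCCCCCCCc1ccc(OCc2ccccc2)cc1)CC=C | intermediate
12 | (4S)-16-[4-(benzyloxy)phenyl]-4-hydroxy-4-methylhexadecan-2-one | C[C@](O)(CCCCCCCCCCCCc1ccc(OCc2ccccc2)cc1)CC(C)=O | intermediate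
13 | propargyl alcohol | C#CCO | starting material
14 | propynal | C#CC=O | intermediate
15 | (2E)-3-({(4S)-16-[4-(benzyloxy)phenyl]-4-methyl-2-oxohexadecan-4-yl}oxy)prop-2-enal | C[C@](O/C=C/C=O)(CCCCCCCCCCCCc1ccc(OCc2ccccc2)cc1)CC(C)=O | intermediate
16 | (1S,5S,7S)-7-{12-[4-(benzyloxy)phenyl]dodecyl}-1,7-dimethyl-2,6-dioxabicyclo[3.3.0]octan-3-one | C[C@]1(CCCCCCCCCCCCc2ccc(OCc3ccccc3)cc2)C[C@]2(C)OC(=O)C[C@@H]2O1 | intermediate
17 | plakortone N | C[C@]1(CCCCCCCCCCCCc2ccc(O)cc2)C[C@]2(C)OC(=O)C[C@@H]2O1 | target

**Step count**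
Total steps: 8. Longest linear sequence: 7 (steps 1, 2, 3, 4, 6, 7, 8); step 5 is a one-step side branch.

**Steps most likely to fail**

Step 7 (carbene-catalysed annulation). A β-alkoxy enal is an untested homoenolate precursor. Three things can go wrong: β-protonation followed by an enolate aldol path, base-induced loss of the vinylogous carboxylate from C6 (hence less base than azolium salt), and facial control that is unproven for this substrate. Both antipodes of the precatalyst are equally available and one calibration run settles the choice; the C4 epimer is separable in any case.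
The fallback sets out from 12 and comes back at 16. The ketone of 12 is treated with LiC≡CCO2Et (ethyl propiolate and LiN(SiMe3)2, 2.5 equiv, CeCl3, THF, −78 °C) to give ethyl (4S,6S)-18-[4-(benzyloxy)phenyl]-4,6-dihydroxy-4,6-dimethyloctadec-2-ynoate F1 together with its C4 epimer. Semihydrogenation (H2, Pd/CaCO3 poisoned with Pb(OAc)2, quinoline, EtOAc) gives ethyl (2Z,4S,6S)-18-[4-(benzyloxy)phenyl]-4,6-dihydroxy-4,6-dimethyloctadec-2-enoate F2, which lactonises with PPTS to (5S)-5-{(2S)-14-[4-(benzyloxy)phenyl]-2-hydroxy-2-methyltetradecyl}-5-methylfuran-2(5H)-one F3. DBU in CH2Cl2 then drives oxa-Michael addition of the C6 hydroxyl onto the butenolide, which can only give the cis-fused lactone 16. The C4 epimer is removed by chromatography at F3 or 16. This costs two more steps and gives up catalyst control at C4.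

Step 6 (oxa-Michael addition to propynal). The nucleophile is a hindered tertiary aldol-type alcohol whose alkoxide can undergo retro-aldol cleavage, and the product carries a leaving group β to the ketone.
The fallback sets out from 11 and comes back at 15, so the tether is installed before the ketone exists. Alcohol 11 is added to ethyl propiolate (PMe3 10 mol%, CH2Cl2, 0 °C) to give ethyl (2E)-3-({(4S)-16-[4-(benzyloxy)phenyl]-4-methylhexadec-1-en-4-yl}oxy)prop-2-enoate F4. Reduction with iBu2AlH (CH2Cl2, −78 °C) gives (2E)-3-({(4S)-16-[4-(benzyloxy)phenyl]-4-methylhexadec-1-en-4-yl}oxy)prop-2-en-1-ol F5. MnO2 (CH2Cl2) gives (2E)-3-({(4S)-16-[4-(benzyloxy)phenyl]-4-methylhexadec-1-en-4-yl}oxy)prop-2-enal F6. Wacker oxidation of the allyl group (PdCl2, CuCl, O2, DMF/H2O) then gives 15 without the β-alkoxy ketone ever meeting a basic medium.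

Step 3 (asymmetric allylboration). Discrimination between methyl and an unbranched alkyl chain may stop near 90:10. The minor C6 enantiomer ends up as a separable diastereomer after step 7, but yield is lost.
The fallback sets out from 4 and comes back at 11, taking C6 from a Sharpless-derived building block instead. Bromide 4 is converted (Mg, THF) into {11-[4-(benzyloxy)phenyl]undecyl}magnesium bromide F7. This opens (S)-2-methylglycidyl tosylate at the epoxide CH2 (CuI 10 mol%, THF, −30 °C; aqueous NH4Cl) to give (2S)-14-[4-(benzyloxy)phenyl]-2-hydroxy-2-methyltetradecyl 4-methylbenzenesulfonate F8. K2CO3 in MeOH closes it to (2S)-2-{12-[4-(benzyloxy)phenyl]dodecyl}-2-methyloxirane F9. CH2=CHMgBr with CuI (10 mol%, THF, −20 °C) opens the epoxide at CH2 to give 11, with no bond to the quaternary carbon ever broken.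

**Further compounds**
F1 | step 7 | ethyl (4S,6S)-18-[4-(benzyloxy)phenyl]-4,6-dihydroxy-4,6-dimethyloctadec-2-ynoate | C[C@](O)(CCCCCCCCCCCCc1ccc(OCc2ccccc2)cc1)C[C@](C)(O)C#CC(=O)OCC
F2 | step 7 | ethyl (2Z,4S,6S)-18-[4-(benzyloxy)phenyl]-4,6-dihydroxy-4,6-dimethyloctadec-2-enoate | C[C@](O)(CCCCCCCCCCCCc1ccc(OCc2ccccc2)cc1)C[C@](C)(O)/C=C\C(=O)OCC
F3 | step 7 | (5S)-5-{(2S)-14-[4-(benzyloxy)phenyl]-2-hydroxy-2-methyltetradecyl}-5-methylfuran-2(5H)-one | C[C@](O)(CCCCCCCCCCCCc1ccc(OCc2ccccc2)cc1)C[C@]1(C)OC(=O)C=C1
F4 | step 6 | ethyl (2E)-3-({(4S)-16-[4-(benzyloxy)phenyl]-4-methylhexadec-1-en-4-yl}oxy)prop-2-enoate | C[C@](O/C=C/C(=O)OCC)(CCCCCCCCCCCCc1ccc(OCc2ccccc2)cc1)CC=C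
F5 | step 6 | (2E)-3-({(4S)-16-[4-(benzyloxy)phenyl]-4-methylhexadec-1-en-4-yl}oxy)prop-2-en-1-ol | C[C@](O/C=C/CO)(CCCCCCCCCCCCc1ccc(OCc2ccccc2)cc1)CC=C
F6 | step 6 | (2E)-3-({(4S)-16-[4-(benzyloxy)phenyl]-4-methylhexadec-1-en-4-yl}oxy)prop-2-enal | C[C@](O/C=C/C=O)(CCCCCCCCCCCCc1ccc(OCc2ccccc2)cc1)CC=C
F7 | step 3 | {11-[4-(benzyloxy)phenyl]undecyl}magnesium bromide | Br[Mg]CCCCCCCCCCCc1ccc(OCc2ccccc2)cc1
F8 | step 3 | (2S)-14-[4-(benzyloxy)phenyl]-2-hydroxy-2-methyltetradecyl 4-methylbenzenesulfonate | C[C@](O)(CCCCCCCCCCCCc1ccc(OCc2ccccc2)cc1)COS(=O)(=O)c1ccc(C)cc1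
F9 | step 3 | (2S)-2-{12-[4-(benzyloxy)phenyl]dodecyl}-2-methyloxirane | C[C@]1(CCCCCCCCCCCCc2ccc(OCc3ccccc3)cc2)CO1
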